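## Retrosynthetic overview

1. Target ⇐ fluoride desilylation of its tetrasilyl ether, so the end-game needs no Lewis acid.
2. Tetrasilyl ether ⇐ one flask: Danheiser benzannulation of a chiral siloxyalkyne with 3-(diethoxymethyl)cyclobutenone builds ring A (the resorcinol aldehyde ring) from open-chain carbons; aqueous TFA then unmasks the aldehyde and closes the dihydrofuran (O–C2 bond, trans set here).
3. Siloxyalkyne ⇐ Kowalski ynolate homologation and O-silylation of an α-aryl-β-siloxy ester.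
4. Ester ⇐ enantioselective rhodium-carbenoid C–H insertion of an aryldiazoacetate into a 4-siloxybenzyl silyl ether (sets C-3 of the target).
5. Ring order: ring A first, dihydrofuran second, same operation; the two hydroxyphenyl rings are bought; the cyclobutenone comes from 3,3-diethoxypropyne and dichloroketene.

Step 4 is run with whichever enantiomer of Rh2(DOSP)4 delivers the 2R centre.

## Route

Step 1
Reactants: 1 methyl 2-(3,5-dihydroxyphenyl)acetate
Product: 2 methyl 2-[3,5-bis(triisopropylsilyloxy)phenyl]acetate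
Conditions: TIPSCl (2.3 equiv), imidazole, DMF, rt
Reagents that add atoms: triisopropylsilyl chloride (TIPSCl), CC(C)[Si](Cl)(C(C)C)C(C)C
Why: Imidazole-promoted O-silylation of both phenols gives bulky TIPS ethers that resist DBU, organolithiums and TFA in later steps and leave with fluoride at the end.

Step 2
Reactants: 2 methyl 2-[3,5-bis(triisopropylsilyloxy)phenyl]acetate
Product: 3 methyl 2-diazo-2-[3,5-bis(triisopropylsilyloxy)phenyl]acetate
Conditions: p-ABSA (1.2 equiv), DBU, dry MeCN, 0 °C → rt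
Reagents that add atoms: 4-acetamidobenzenesulfonyl azide (p-ABSA), CC(=O)Nc1ccc(cc1)S(=O)(=O)N=[N+]=[N-]
Why: Regitz diazo transfer to the methylene activated by both aryl and ester gives the donor/acceptor diazo ester.

Step 3
Reactants: 4 4-(hydroxymethyl)phenol
Product: 5 tert-butyl{[4-(tert-butyldimethylsilyloxy)phenyl]methoxy}dimethylsilane
Conditions: TBSCl (2.3 equiv), imidazole, DMF, rt
Reagents that add atoms: tert-butyldimethylsilyl chloride (TBSCl), CC(C)(C)[Si](C)(C)Cl
Why: Standard double silylation of phenol and benzylic alcohol gives the electron-rich benzyl silyl ether whose O–CH2 hydrogens are activated for carbenoid insertion.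

Step 4
Reactants: 3 methyl 2-diazo-2-[3,5-bis(triisopropylsilyloxy)phenyl]acetate; 5 tert-butyl{[4-(tert-butyldimethylsilyloxy)phenyl]methoxy}dimethylsilane (2 equiv, excess recovered)
Product: 6 methyl (2R,3R)-2-[3,5-bis(triisopropylsilyloxy)phenyl]-3-(tert-butyldimethylsilyloxy)-3-[4-(tert-butyldimethylsilyloxy)phenyl]propanoate
Conditions: Rh2(DOSP)4 (dirhodium tetrakis[N-(4-dodecylbenzenesulfonyl)prolinate], 1 mol %) as the single enantiomer that gives (2R,3R)-6, 2,2-dimethylbutane, rt, 3 added over 2 h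
Reagents that add atoms: none
Why: Davies-type intermolecular C–H insertion of a donor/acceptor rhodium carbenoid into the activated benzylic C–H of a benzyl silyl ether (an aldol surrogate), in which the chiral dirhodium tetraprolinate fixes the face of the carbenoid that is attacked and so sets C-2 as R (the future C-3 of the target), while the syn C-3 centre formed alongside is erased later.

Step 5
Reactants: 6 methyl (2R,3R)-2-[3,5-bis(triisopropylsilyloxy)phenyl]-3-(tert-butyldimethylsilyloxy)-3-[4-(tert-butyldimethylsilyloxy)phenyl]propanoate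
Product: 8 triisopropyl{[(3S,4R)-3-[3,5-bis(triisopropylsilyloxy)phenyl]-4-(tert-butyldimethylsilyloxy)-4-[4-(tert-butyldimethylsilyloxy)phenyl]but-1-yn-1-yl]oxy}silane, via lithium ynolate 7 (not isolated)
Conditions: CH2Br2, LiTMP, THF, −78 °C (ester premixed with CH2Br2); LiHMDS; n-BuLi, −78 °C → rt; TIPSCl, −78 °C → rt
Reagents that add atoms: dibromomethane, BrCBr; triisopropylsilyl chloride (TIPSCl), CC(C)[Si](Cl)(C(C)C)C(C)C
Why: Kowalski ester homologation, in which LiCHBr2 adds to the ester, the dibromoketone enolate undergoes Br–Li exchange and a carbenoid 1,2-shift of the chiral alkyl group with retention to give ynolate 7, and the bulky TIPSCl silylates on oxygen (the descriptor at the aryl-bearing carbon changes from R to S only because the priorities change).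

Step 6
Reactants: 9 3,3-diethoxyprop-1-yne
Product: 10 4,4-dichloro-3-(diethoxymethyl)cyclobut-2-en-1-one
Conditions: Cl3CCOCl, Zn–Cu couple, DME, Et2O, rt
Reagents that add atoms: trichloroacetyl chloride, ClC(=O)C(Cl)(Cl)Cl
Why: [2+2] cycloaddition of electrophilic dichloroketene, generated by zinc dechlorination of the acid chloride, across the terminal alkyne with the unsubstituted alkyne carbon bonding to the ketene carbonyl carbon, DME sequestering ZnCl2 to protect the acetal.

Step 7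
Reactants: 10 4,4-dichloro-3-(diethoxymethyl)cyclobut-2-en-1-one
Product: 11 3-(diethoxymethyl)cyclobut-2-en-1-one
Conditions: Zn dust, AcOH, TMEDA, EtOH, 0 °C → rt
Reagents that add atoms: none
Why: Zinc-mediated reductive removal of both α-chlorines under TMEDA-buffered AcOH in ethanol (the Danheiser cyclobutenone protocol) leaves the diethyl acetal and the strained enone intact.

Step 8
Reactants: 8 triisopropyl{[(3S,4R)-3-[3,5-bis(triisopropylsilyloxy)phenyl]-4-(tert-butyldimethylsilyloxy)-4-[4-(tert-butyldimethylsilyloxy)phenyl]but-1-yn-1-yl]oxy}silane; 11 3-(diethoxymethyl)cyclobut-2-en-1-one (1.1 equiv)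
Product: 14 (2S,3S)-2-[4-(tert-butyldimethylsilyloxy)phenyl]-3-[3,5-bis(triisopropylsilyloxy)phenyl]-4-(triisopropylsilyloxy)-2,3-dihydro-1-benzofuran-6-carbaldehyde, via vinylketene 12 (not isolated), via resorcinol monosilyl ether 13 (not isolated)
Conditions: toluene, 80 → 110 °C; then cool, CH2Cl2, TFA, H2O, 0 °C → rt
Reagents that add atoms: water, O
Why: Proposed new method: thermal 4π opening of 11 gives vinylketene 12, which adds [2+2] to the siloxyalkyne (nucleophilic alkyne carbon to ketene carbon), and 4π opening, 6π closure and tautomerisation build ring A as phenol 13 with the free OH ortho to the side chain and the acetal para to it, after which aqueous TFA in the same flask hydrolyses the acetal and ionises the 4-siloxybenzylic silyl ether so that the phenol closes the dihydrofuran 5-exo, the new C-2 centre being set trans to the fixed C-3 aryl under kinetic and thermodynamic (reversible ionisation) control; the closest known reactions are the Danheiser benzannulation of siloxyalkynes with cyclobutenones and the acid-mediated cyclisation of 2-(2-hydroxyaryl)-1,2-diarylethanol derivatives to trans-2,3-diaryl-2,3-dihydrobenzofurans.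

Step 9
Reactants: 14 (2S,3S)-2-[4-(tert-butyldimethylsilyloxy)phenyl]-3-[3,5-bis(triisopropylsilyloxy)phenyl]-4-(triisopropylsilyloxy)-2,3-dihydro-1-benzofuran-6-carbaldehyde
Product: 15 (2S,3S)-3-(3,5-dihydroxyphenyl)-4-hydroxy-2-(4-hydroxyphenyl)-2,3-dihydro-1-benzofuran-6-carbaldehyde
Conditions: Bu4NF (TBAF, 5 equiv), AcOH (5 equiv), THF, 0 °C → rt
Reagents that add atoms: none
Why: Fluoride cleavage of the four aryl silyl ethers under acetic acid buffering leaves the aldehyde and both stereocentres untouched, and any reversible opening at C-2 through the phenoxide returns the trans isomer.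

## Compound list

1 | methyl 2-(3,5-dihydroxyphenyl)acetate | COC(=O)Cc1cc(O)cc(O)c1 | starting material
2 | methyl 2-[3,5-bis(triisopropylsilyloxy)phenyl]acetate | COC(=O)Cc1cc(O[Si](C(C)C)(C(C)C)C(C)C)cc(O[Si](C(C)C)(C(C)C)C(C)C)c1 | intermediate
3 | methyl 2-diazo-2-[3,5-bis(triisopropylsilyloxy)phenyl]acetate | COC(=O)C(=[N+]=[N-])c1cc(O[Si](C(C)C)(C(C)C)C(C)C)cc(O[Si](C(C)C)(C(C)C)C(C)C)c1 | intermediate
4 | 4-(hydroxymethyl)phenol (4-hydroxybenzyl alcohol) | OCc1ccc(O)cc1 | starting material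
5 | tert-butyl{[4-(tert-butyldimethylsilyloxy)phenyl]methoxy}dimethylsilane | CC(C)(C)[Si](C)(C)OCc1ccc(O[Si](C)(C)C(C)(C)C)cc1 | intermediate
6 | methyl (2R,3R)-2-[3,5-bis(triisopropylsilyloxy)phenyl]-3-(tert-butyldimethylsilyloxy)-3-[4-(tert-butyldimethylsilyloxy)phenyl]propanoate (syn) | COC(=O)[C@H](c1cc(O[Si](C(C)C)(C(C)C)C(C)C)cc(O[Si](C(C)C)(C(C)C)C(C)C)c1)[C@@H](O[Si](C)(C)C(C)(C)C)c1ccc(O[Si](C)(C)C(C)(C)C)cc1 | intermediate
7 | lithium (3S,4R)-3-[3,5-bis(triisopropylsilyloxy)phenyl]-4-(tert-butyldimethylsilyloxy)-4-[4-(tert-butyldimethylsilyloxy)phenyl]but-1-yn-1-olate | [Li+].[O-]C#C[C@H](c1cc(O[Si](C(C)C)(C(C)C)C(C)C)cc(O[Si](C(C)C)(C(C)C)C(C)C)c1)[C@@H](O[Si](C)(C)C(C)(C)C)c1ccc(O[Si](C)(C)C(C)(C)C)cc1 | intermediate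
8 | triisopropyl{[(3S,4R)-3-[3,5-bis(triisopropylsilyloxy)phenyl]-4-(tert-butyldimethylsilyloxy)-4-[4-(tert-butyldimethylsilyloxy)phenyl]but-1-yn-1-yl]oxy}silane | CC(C)[Si](OC#C[C@H](c1cc(O[Si](C(C)C)(C(C)C)C(C)C)cc(O[Si](C(C)C)(C(C)C)C(C)C)c1)[C@@H](O[Si](C)(C)C(C)(C)C)c1ccc(O[Si](C)(C)C(C)(C)C)cc1)(C(C)C)C(C)C | intermediate
9 | 3,3-diethoxyprop-1-yne | C#CC(OCC)OCC | starting material
10 | 4,4-dichloro-3-(diethoxymethyl)cyclobut-2-en-1-one | CCOC(OCC)C1=CC(=O)C1(Cl)Cl | intermediate
11 | 3-(diethoxymethyl)cyclobut-2-en-1-one | CCOC(OCC)C1=CC(=O)C1 | intermediate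
12 | 3-(diethoxymethyl)buta-1,3-dien-1-one (vinylketene) | CCOC(OCC)C(=C)C=C=O | intermediate
13 | 5-(diethoxymethyl)-2-[(1S,2R)-1-[3,5-bis(triisopropylsilyloxy)phenyl]-2-(tert-butyldimethylsilyloxy)-2-[4-(tert-butyldimethylsilyloxy)phenyl]ethyl]-3-(triisopropylsilyloxy)phenol | CCOC(OCC)c1cc(O)c([C@H](c2cc(O[Si](C(C)C)(C(C)C)C(C)C)cc(O[Si](C(C)C)(C(C)C)C(C)C)c2)[C@@H](O[Si](C)(C)C(C)(C)C)c2ccc(O[Si](C)(C)C(C)(C)C)cc2)c(O[Si](C(C)C)(C(C)C)C(C)C)c1 | intermediate
14 | (2S,3S)-2-[4-(tert-butyldimethylsilyloxy)phenyl]-3-[3,5-bis(triisopropylsilyloxy)phenyl]-4-(triisopropylsilyloxy)-2,3-dihydro-1-benzofuran-6-carbaldehyde | O=Cc1cc(O[Si](C(C)C)(C(C)C)C(C)C)c2c(c1)O[C@H](c1ccc(O[Si](C)(C)C(C)(C)C)cc1)[C@H]2c1cc(O[Si](C(C)C)(C(C)C)C(C)C)cc(O[Si](C(C)C)(C(C)C)C(C)C)c1 | intermediate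
15 | (2S,3S)-3-(3,5-dihydroxyphenyl)-4-hydroxy-2-(4-hydroxyphenyl)-2,3-dihydro-1-benzofuran-6-carbaldehyde | O=Cc1cc(O)c2c(c1)O[C@H](c1ccc(O)cc1)[C@H]2c1cc(O)cc(O)c1 | target

## Step count and risks

Total steps: 9. Longest linear sequence: 6 (steps 1, 2, 4, 5, 8, 9).

Steps most likely to fail:

Step 5. LiCHBr2 must add to a hindered α-aryl-β-siloxy ester; enolisation would epimerise C-2 or expel siloxide. The fallback sets out from 6 and comes back at 7, and from there at 8. i-Bu2AlH in toluene at −78 °C reduces 6 to the aldehyde F1. CBr4/PPh3 with 2,6-lutidine in CH2Cl2 at 0 °C, a non-basic olefination that spares the α-aryl centre, gives the 1,1-dibromoalkene F2. n-BuLi (2.1 equiv, THF, −78 °C) converts F2 in Corey–Fuchs fashion into the lithium acetylide F3, with C-3 and C-4 arranged as in 8. F3 is oxidised in the same flask with lithium tert-butyl peroxide (t-BuOOH/LiHMDS, −78 → 0 °C) to ynolate 7, which TIPSCl silylates to 8 as in step 5.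

Step 6. The acetal-bearing alkyne is a weak nucleophile toward dichloroketene, and ZnCl2 may ionise the acetal. The fallback sets out from 8 and comes back at 14; only the cyclobutenone partner changes. Commercial 3-ethoxycyclobut-2-en-1-one (CCOC1=CC(=O)C1) takes up CH2=CHMgBr in a 1,2-addition (THF, −78 °C), and dilute HCl effects hydrolytic transposition to 3-ethenylcyclobut-2-en-1-one F4. Heated with 8 in toluene, F4 opens to the vinylketene F5 and gives the 5-ethenyl resorcinol monosilyl ether F6. TFA in CH2Cl2 closes F6 to the 6-ethenyl dihydrobenzofuran F7. Lemieux–Johnson cleavage of the styrene (OsO4 cat., NaIO4, 2,6-lutidine, dioxane/H2O) then gives aldehyde 14.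

Step 8. The β-branched siloxyalkyne may add slowly, and in the acid stage E1 loss of the C-3 proton from the benzylic cation would give a triarylethylene and destroy the stereocentre. The fallback sets out from 13 and comes back at 15. The sequence is stopped after the thermal stage and 13 is isolated. Bu4NF in THF removes all five silyl groups to give the hexol acetal F8. On gentle warming in dilute aqueous AcOH/MeCN the acetal hydrolyses and the 4-hydroxybenzylic alcohol dehydrates to the neutral p-quinone methide F9. F9 is closed by 1,6-oxa-conjugate addition of either resorcinol OH (ring A is symmetric) to give the trans target 15 directly, without a free benzylic cation and without step 9.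

## Further compounds

F1 | step 5 | (2R,3R)-2-[3,5-bis(triisopropylsilyloxy)phenyl]-3-(tert-butyldimethylsilyloxy)-3-[4-(tert-butyldimethylsilyloxy)phenyl]propanal | O=C[C@H](c1cc(O[Si](C(C)C)(C(C)C)C(C)C)cc(O[Si](C(C)C)(C(C)C)C(C)C)c1)[C@@H](O[Si](C)(C)C(C)(C)C)c1ccc(O[Si](C)(C)C(C)(C)C)cc1
F2 | step 5 | (3R,4R)-1,1-dibromo-3-[3,5-bis(triisopropylsilyloxy)phenyl]-4-(tert-butyldimethylsilyloxy)-4-[4-(tert-butyldimethylsilyloxy)phenyl]but-1-ene | BrC(Br)=C[C@H](c1cc(O[Si](C(C)C)(C(C)C)C(C)C)cc(O[Si](C(C)C)(C(C)C)C(C)C)c1)[C@@H](O[Si](C)(C)C(C)(C)C)c1ccc(O[Si](C)(C)C(C)(C)C)cc1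
F3 | step 5 | lithium acetylide of 3-[3,5-bis(triisopropylsilyloxy)phenyl]-4-(tert-butyldimethylsilyloxy)-4-[4-(tert-butyldimethylsilyloxy)phenyl]but-1-yne, C-3 and C-4 arranged as in 8 | [Li]C#C[C@H](c1cc(O[Si](C(C)C)(C(C)C)C(C)C)cc(O[Si](C(C)C)(C(C)C)C(C)C)c1)[C@@H](O[Si](C)(C)C(C)(C)C)c1ccc(O[Si](C)(C)C(C)(C)C)cc1
F4 | step 6 | 3-ethenylcyclobut-2-en-1-one | C=CC1=CC(=O)C1
F5 | step 6 | 3-methylidenepenta-1,4-dien-1-one (vinylketene) | C=CC(=C)C=C=O
F6 | step 6 | 5-ethenyl-2-[(1S,2R)-1-[3,5-bis(triisopropylsilyloxy)phenyl]-2-(tert-butyldimethylsilyloxy)-2-[4-(tert-butyldimethylsilyloxy)phenyl]ethyl]-3-(triisopropylsilyloxy)phenol | C=Cc1cc(O)c([C@H](c2cc(O[Si](C(C)C)(C(C)C)C(C)C)cc(O[Si](C(C)C)(C(C)C)C(C)C)c2)[C@@H](O[Si](C)(C)C(C)(C)C)c2ccc(O[Si](C)(C)C(C)(C)C)cc2)c(O[Si](C(C)C)(C(C)C)C(C)C)c1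
F7 | step 6 | (2S,3S)-2-[4-(tert-butyldimethylsilyloxy)phenyl]-3-[3,5-bis(triisopropylsilyloxy)phenyl]-6-ethenyl-4-(triisopropylsilyloxy)-2,3-dihydro-1-benzofuran | C=Cc1cc(O[Si](C(C)C)(C(C)C)C(C)C)c2c(c1)O[C@H](c1ccc(O[Si](C)(C)C(C)(C)C)cc1)[C@H]2c1cc(O[Si](C(C)C)(C(C)C)C(C)C)cc(O[Si](C(C)C)(C(C)C)C(C)C)c1
F8 | step 8 | 5-(diethoxymethyl)-2-[(1S,2R)-1-(3,5-dihydroxyphenyl)-2-hydroxy-2-(4-hydroxyphenyl)ethyl]benzene-1,3-diol | CCOC(OCC)c1cc(O)c([C@H](c2cc(O)cc(O)c2)[C@@H](O)c2ccc(O)cc2)c(O)c1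
F9 | step 8 | 4-[(1S)-1-(3,5-dihydroxyphenyl)-2-(4-oxocyclohexa-2,5-dien-1-ylidene)ethyl]-3,5-dihydroxybenzaldehyde | O=Cc1cc(O)c([C@H](c2cc(O)cc(O)c2)C=C2C=CC(=O)C=C2)c(O)c1
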